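The 3,7-dioxabicyclo[3.3.0]octane core (ring A: C1, C2, O3, C4, C5; ring B: C1, C5, C6, O7, C8; guaiacyl on C2) is unravelled at C1–C8 and C2–O3. The feature exploited: C5 carries both C4–O3 and C6–O7, so O3, O7 and C8 can be stored as a 1,3-dioxane formal. C2 is a para-oxygenated benzylic carbon, so C1=C2 can be an E-styrene. The precursor, a cis-4-aryl-5-styryl-1,3-dioxane from an Evans syn aldol, is an isomer of the protected target. Catalytic TMSOTf opens the acetal. Oxonium-Prins attack of C1 on C8 closes ring B, and O3 captures the C2 cation to close ring A, setting C1 and C2.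

Key step: step 7

Remark: 4-(allyloxy)-3-methoxybenzaldehyde (O-allylvanillin) is taken as a catalogue compound; if it is not at hand, vanillin is allylated exactly as in step 1.

Step 1
Reactants: 1 3-hydroxy-4,5-dimethoxybenzaldehyde
Product: 2 3-(allyloxy)-4,5-dimethoxybenzaldehyde
Conditions: allyl bromide, K2CO3, DMF, rt
Reagents that add atoms: allyl bromide, C=CCBr
Why: Williamson ether synthesis at the only acidic OH gives an allyl ether that should withstand the bases, boron and silyl triflates and hydride used later and can be removed at the end without touching benzylic C–O bonds.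

Step 2
Reactants: 3 4-(allyloxy)-3-methoxybenzaldehyde; 4 (2-carboxyethyl)triphenylphosphonium bromide
Product: 6 (E)-4-[4-(allyloxy)-3-methoxyphenyl]but-3-enoic acid, via carboxylate ylide 5 (not isolated)
Conditions: 4, NaN(SiMe3)2 (2 equiv per 4), THF, 0 °C; then 3, −78 °C → rt; 1 M HCl work-up
Reagents that add atoms: sodium hexamethyldisilazide, C[Si](C)(C)[N-][Si](C)(C)C.[Na+] (sodium only in 5)
Why: Wittig olefination in which the carboxylate-bearing ylide 5 favours the E-alkene with aromatic aldehydes, and conjugation with the arene keeps the double bond in the β,γ-position.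

Step 3
Reactants: 6 (E)-4-[4-(allyloxy)-3-methoxyphenyl]but-3-enoic acid; 7 (S)-4-benzyl-1,3-oxazolidin-2-one
Product: 9 (4S)-3-{(E)-4-[4-(allyloxy)-3-methoxyphenyl]but-3-enoyl}-4-benzyl-1,3-oxazolidin-2-one, via mixed pivalic anhydride 8 (not isolated)
Conditions: PivCl, Et3N, THF, −20 °C; then 7, LiCl, −20 °C → rt
Reagents that add atoms: pivaloyl chloride, CC(C)(C)C(=O)Cl (pivaloyl group only in 8)
Why: N-acylation of the oxazolidinone through the mixed anhydride 8 (LiCl-assisted) takes place at the less hindered carbonyl and needs no strong base, so the β,γ-alkene should stay in place.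

Step 4
Reactants: 9 (4S)-3-{(E)-4-[4-(allyloxy)-3-methoxyphenyl]but-3-enoyl}-4-benzyl-1,3-oxazolidin-2-one; 2 3-(allyloxy)-4,5-dimethoxybenzaldehyde
Product: 12 (4S)-4-benzyl-3-{(2S,3E)-2-[(S)-[3-(allyloxy)-4,5-dimethoxyphenyl](hydroxy)methyl]-4-[4-(allyloxy)-3-methoxyphenyl]but-3-enoyl}-1,3-oxazolidin-2-one (syn aldol), via boron dienolate 10 (not isolated), via boron aldolate 11 (not isolated)
Conditions: Bu2BOTf, Et3N, CH2Cl2, −78 → 0 °C; then 2, −78 → 0 °C; pH 7 buffer, MeOH, 30% H2O2, 0 °C
Reagents that add atoms: dibutylboron triflate, CCCCB(CCCC)OS(=O)(=O)C(F)(F)F (boron and butyl groups only in 10 and 11)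
Why: Evans syn aldol: soft enolisation gives the Z-configured boron dienolate 10, which reacts at its α-carbon through a closed Zimmerman–Traxler chair on the face left open by the benzyl group of the (S)-auxiliary, so that the future C5 (2S) and C6 (carbinol S) are set syn in one event, and buffered peroxide frees 12 from aldolate 11.

Step 5
Reactants: 12 syn aldol
Product: 13 (1S,2R,3E)-1-[3-(allyloxy)-4,5-dimethoxyphenyl]-4-[4-(allyloxy)-3-methoxyphenyl]-2-(hydroxymethyl)but-3-en-1-ol
Conditions: LiBH4, MeOH (1 equiv), THF, 0 °C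
Reagents that add atoms: none
Why: Reductive cleavage of the N-acyl oxazolidinone with LiBH4 takes place at the exocyclic carbonyl, leaves both stereocentres, the styrene and the allyl ethers untouched and returns the auxiliary.

Step 6
Reactants: 13 (1S,2R,3E)-diol
Product: 14 (4S,5R)-4-[3-(allyloxy)-4,5-dimethoxyphenyl]-5-{(E)-2-[4-(allyloxy)-3-methoxyphenyl]ethenyl}-1,3-dioxane
Conditions: CH2Br2, NaH, DMF, 0 °C → rt
Reagents that add atoms: dibromomethane, BrCBr
Why: Double Williamson alkylation of the dialkoxide with CH2Br2 (methylene acetal formation under basic conditions) closes the six-membered formal without any acid that could ionise the benzylic alcohol or start the Prins reaction early, and both stereocentres are carried over as the cis-4,5 pair (aryl equatorial, styryl axial).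

Step 7
Reactants: 14 (4S,5R)-4-aryl-5-styryl-1,3-dioxane
Product: 17 (1R,2S,5R,6S)-2-[4-(allyloxy)-3-methoxyphenyl]-6-[3-(allyloxy)-4,5-dimethoxyphenyl]-3,7-dioxabicyclo[3.3.0]octane (both aryl groups exo), via oxocarbenium triflate 15 (not isolated), via benzylic cation triflate 16 (not isolated)
Conditions: TMSOTf (0.2 equiv), 4 Å MS, CH2Cl2 (0.01 M), −78 → −20 °C; Et3N quench
Reagents that add atoms: trimethylsilyl triflate, C[Si](C)(C)OS(=O)(=O)C(F)(F)F (silyl group and triflate only in 15 and 16, released again; 17 holds no reagent atoms)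
Why: TMSOTf silylates the less hindered acetal oxygen of 14 (dioxane O1, on the primary C6), the dioxane C2–O1 bond breaks to give oxocarbenium 15 (CH2=O+ on the benzylic oxygen), its CH2 carbon (future C8) is attacked by the styrene β-carbon (future C1), and the para-allyloxybenzyl cation 16 is captured by the silyloxy oxygen (future O3) with release of TMSOTf, so the step is a catalytic isomerisation. The closest known reaction type is the acetal-initiated oxonium-Prins cyclisation of styrenes to tetrahydrofurans with internal oxygen termination (Prins bicyclisation). Ring B closes 5-exo-trig at the styrene with the oxocarbenium endocyclic (C1–C8), and ring A closes by five-membered capture of the exocyclic benzylic cation (C2–O3, formally 5-endo with respect to the original alkene). C1 is controlled by C5: the small CH2OSiMe3 arm takes the inside position at the alkene where its oxygen supports the growing charge at C2, only this cis arrangement can be captured, and a trans cation should lose its C1 proton and re-enter by reprotonation of the benzylidene tetrahydrofuran; C2 is controlled by the E geometry (anti addition of C8 and O3) and by closure with the aryl group on the convex face. The step needs acetal opening towards an oxocarbenium on O7 and not on O3, attack by C1 and not by C2 (5-exo against 6-endo or 2-oxonia-Cope), and kinetic control at the acid-labile benzylic C2 and C6. These should be secured by the steric difference between the two acetal oxygens, by the benzylic stabilisation that polarises the styrene towards C1 attack, and by low temperature, catalytic acid, high dilution and the amine quench.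

Step 8
Reactants: 17 diallyl ether of the target
Product: 18 (1R,2S,5R,6S)-2-(4-hydroxy-3-methoxyphenyl)-6-(3-hydroxy-4,5-dimethoxyphenyl)-3,7-dioxabicyclo[3.3.0]octane (CNP0324902.1)
Conditions: Pd(PPh3)4 (5 mol %), morpholine, THF, rt
Reagents that add atoms: none
Why: Tsuji–Trost-type deallylation: zerovalent palladium ionises both aryl allyl ethers to π-allyl complexes that morpholine captures, under neutral non-reductive conditions that should leave the two benzylic ethers and all four stereocentres untouched.

Compound list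
1 | 3-hydroxy-4,5-dimethoxybenzaldehyde | COc1cc(C=O)cc(O)c1OC | starting material
2 | 3-(allyloxy)-4,5-dimethoxybenzaldehyde | COc1cc(C=O)cc(OCC=C)c1OC | intermediate
3 | 4-(allyloxy)-3-methoxybenzaldehyde | COc1cc(C=O)ccc1OCC=C | starting material
4 | (2-carboxyethyl)triphenylphosphonium bromide | OC(=O)CC[P+](c1ccccc1)(c1ccccc1)c1ccccc1.[Br-] | starting material
5 | sodium 3-(triphenyl-λ5-phosphanylidene)propanoate (carboxylate ylide, not isolated) | [Na+].[O-]C(=O)CC=P(c1ccccc1)(c1ccccc1)c1ccccc1 | intermediate
6 | (E)-4-[4-(allyloxy)-3-methoxyphenyl]but-3-enoic acid | COc1cc(/C=C/CC(=O)O)ccc1OCC=C | intermediate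
7 | (S)-4-benzyl-1,3-oxazolidin-2-one | O=C1N[C@@H](Cc2ccccc2)CO1 | starting material
8 | (E)-4-[4-(allyloxy)-3-methoxyphenyl]but-3-enoic pivalic anhydride (not isolated) | COc1cc(/C=C/CC(=O)OC(=O)C(C)(C)C)ccc1OCC=C | intermediate
9 | (4S)-3-{(E)-4-[4-(allyloxy)-3-methoxyphenyl]but-3-enoyl}-4-benzyl-1,3-oxazolidin-2-one | COc1cc(/C=C/CC(=O)N2[C@@H](Cc3ccccc3)COC2=O)ccc1OCC=C | intermediate
10 | Z-configured dibutylboron dienolate of 9 (not isolated) | CCCCB(CCCC)O/C(=C\C=C\c1ccc(OCC=C)c(OC)c1)N1[C@@H](Cc2ccccc2)COC1=O | intermediate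
11 | dibutylboron aldolate of 12 (not isolated) | O=C(N1[C@@H](Cc2ccccc2)COC1=O)[C@@H](/C=C/c1ccc(OCC=C)c(OC)c1)[C@H](OB(CCCC)CCCC)c1cc(OCC=C)c(OC)c(OC)c1 | intermediate
12 | (4S)-4-benzyl-3-{(2S,3E)-2-[(S)-[3-(allyloxy)-4,5-dimethoxyphenyl](hydroxy)methyl]-4-[4-(allyloxy)-3-methoxyphenyl]but-3-enoyl}-1,3-oxazolidin-2-one | O=C(N1[C@@H](Cc2ccccc2)COC1=O)[C@@H](/C=C/c1ccc(OCC=C)c(OC)c1)[C@H](O)c1cc(OCC=C)c(OC)c(OC)c1 | intermediate
13 | (1S,2R,3E)-1-[3-(allyloxy)-4,5-dimethoxyphenyl]-4-[4-(allyloxy)-3-methoxyphenyl]-2-(hydroxymethyl)but-3-en-1-ol | OC[C@@H](/C=C/c1ccc(OCC=C)c(OC)c1)[C@H](O)c1cc(OCC=C)c(OC)c(OC)c1 | intermediate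
14 | (4S,5R)-4-[3-(allyloxy)-4,5-dimethoxyphenyl]-5-{(E)-2-[4-(allyloxy)-3-methoxyphenyl]ethenyl}-1,3-dioxane | C1OC[C@@H](/C=C/c2ccc(OCC=C)c(OC)c2)[C@@H](c2cc(OCC=C)c(OC)c(OC)c2)O1 | intermediate
15 | ring-opened O-methylidene oxocarbenium triflate with primary OSiMe3 group (not isolated) | C=[O+][C@H](c1cc(OCC=C)c(OC)c(OC)c1)[C@@H](CO[Si](C)(C)C)/C=C/c1ccc(OCC=C)c(OC)c1.[O-]S(=O)(=O)C(F)(F)F | intermediate
16 | ring B tetrahydrofuran carrying the para-allyloxybenzyl cation, triflate salt (not isolated) | C1O[C@H](c2cc(OCC=C)c(OC)c(OC)c2)[C@@H](CO[Si](C)(C)C)[C@H]1[CH+]c1ccc(OCC=C)c(OC)c1.[O-]S(=O)(=O)C(F)(F)F | intermediate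
17 | (1R,2S,5R,6S)-2-[4-(allyloxy)-3-methoxyphenyl]-6-[3-(allyloxy)-4,5-dimethoxyphenyl]-3,7-dioxabicyclo[3.3.0]octane | COc1cc([C@H]2OC[C@H]3[C@@H]2CO[C@@H]3c2cc(OCC=C)c(OC)c(OC)c2)ccc1OCC=C | intermediate
18 | (1R,2S,5R,6S)-2-(4-hydroxy-3-methoxyphenyl)-6-(3-hydroxy-4,5-dimethoxyphenyl)-3,7-dioxabicyclo[3.3.0]octane | COc1cc([C@H]2OC[C@H]3[C@@H]2CO[C@@H]3c2cc(O)c(OC)c(OC)c2)ccc1O | target

Total step count: 8. Longest linear sequence: 7 steps (3 → 6 → 9 → 12 → 13 → 14 → 17 → 18).

Steps most likely to fail

Step 7. Three things may go wrong.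
- The acetal may open in the wrong sense, placing the oxocarbenium on O3.
- The styrene may be attacked on the face that puts the cationic arm trans to the CH2O arm, so that capture fails.
- Long acid contact may epimerise the benzylic centres.

The fallback splits the cascade into two stages, so that C1 is set by protonation under ring-fusion control and not in the C–C bond formation. It sets out from 14. Stoichiometric TMSOTf with 2,6-di-tert-butyl-4-methylpyridine in CH2Cl2 at −78 °C should still close C1–C8 but end by loss of the C1 proton, giving the trimethylsilyl ether of the 4-benzylidene tetrahydrofuran F1. K2CO3 in MeOH then frees the 4-benzylidene tetrahydrofuran-3-ylmethanol F2. Catalytic camphorsulfonic acid in CH2Cl2 at 0 °C protonates the electron-rich styrene reversibly at C1, and only the cis cation can be captured by the primary OH (acid-catalysed Markovnikov hydroalkoxylation). This comes back to the route at 17.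

Step 6. Intermolecular formal formation (oligomerisation) may compete with ring closure, and the second alkylation may stall. The fallback gives up the cyclic acetal and differentiates the two oxygens. It sets out from 13. TBSCl and imidazole in DMF silylate the primary OH to give the primary tert-butyldimethylsilyl ether F3. MOMCl and iPr2NEt in CH2Cl2 then give the benzylic methoxymethyl ether F4. Catalytic TMSOTf in CH2Cl2 at −78 °C ionises this acyclic mixed acetal, which can form an oxocarbenium only on O7. The same C1–C8 Prins closure follows, and the silyl ether oxygen captures the C2 cation and hands its silyl group to methoxide. This bypasses 14 and comes back to the route at 17.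

Step 4. Enolisation of the styrylacetyl imide may let the double bond drift into conjugation. The dienolate may react at its γ-carbon. The doubly activated C–H of the adduct may epimerise, or the adduct may undergo retro-aldol cleavage, during work-up. The fallback uses a titanium enolate of a thiazolidinethione, which is enolised at low temperature and gives up its auxiliary to a mild hydride. It sets out from 6. EDC·HCl and DMAP couple 6 with (S)-4-benzyl-1,3-thiazolidine-2-thione to give the N-acyl thiazolidinethione F5. TiCl4, iPr2NEt and N-methylpyrrolidinone in CH2Cl2 at −78 °C, followed by 2, should give the syn aldol of the same absolute sense F6. NaBH4 in THF–EtOH removes the auxiliary directly, and the sequence comes back to the route at 13.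

Further compounds
F1 | step 7 | {[(2S,3R,4Z)-2-[3-(allyloxy)-4,5-dimethoxyphenyl]-4-{[4-(allyloxy)-3-methoxyphenyl]methylidene}oxolan-3-yl]methoxy}trimethylsilane | C1O[C@H](c2cc(OCC=C)c(OC)c(OC)c2)[C@@H](CO[Si](C)(C)C)/C1=C/c1ccc(OCC=C)c(OC)c1
F2 | step 7 | [(2S,3R,4Z)-2-[3-(allyloxy)-4,5-dimethoxyphenyl]-4-{[4-(allyloxy)-3-methoxyphenyl]methylidene}oxolan-3-yl]methanol | C1O[C@H](c2cc(OCC=C)c(OC)c(OC)c2)[C@@H](CO)/C1=C/c1ccc(OCC=C)c(OC)c1
F3 | step 6 | (1S,2R,3E)-1-[3-(allyloxy)-4,5-dimethoxyphenyl]-4-[4-(allyloxy)-3-methoxyphenyl]-2-{[(tert-butyldimethylsilyl)oxy]methyl}but-3-en-1-ol | CC(C)(C)[Si](C)(C)OC[C@@H](/C=C/c1ccc(OCC=C)c(OC)c1)[C@H](O)c1cc(OCC=C)c(OC)c(OC)c1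
F4 | step 6 | methoxymethyl ether of F3 at the benzylic oxygen | CC(C)(C)[Si](C)(C)OC[C@@H](/C=C/c1ccc(OCC=C)c(OC)c1)[C@H](OCOC)c1cc(OCC=C)c(OC)c(OC)c1
F5 | step 4 | (E)-4-[4-(allyloxy)-3-methoxyphenyl]-1-[(4S)-4-benzyl-2-sulfanylidene-1,3-thiazolidin-3-yl]but-3-en-1-one | COc1cc(/C=C/CC(=O)N2[C@@H](Cc3ccccc3)CSC2=S)ccc1OCC=C
F6 | step 4 | (2S,3E)-2-[(S)-[3-(allyloxy)-4,5-dimethoxyphenyl](hydroxy)methyl]-4-[4-(allyloxy)-3-methoxyphenyl]-1-[(4S)-4-benzyl-2-sulfanylidene-1,3-thiazolidin-3-yl]but-3-en-1-one | O=C(N1[C@@H](Cc2ccccc2)CSC1=S)[C@@H](/C=C/c1ccc(OCC=C)c(OC)c1)[C@H](O)c1cc(OCC=C)c(OC)c(OC)c1
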